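**Retrosynthetic overview**

1. Target 25 ⇐ 24 (fluoride removes three silicon-based phenol protecting groups) ⇐ 20 ⇐ 19: the C6 prenyl group of ring B is made from a C6 ester via a benzylic phosphate and an alkenyl Grignard reagent.
2. 19 ⇐ three components in one flask: propynylbenzofuran 11 (ring A, C5, C4a, C4), 2,2-dimethyloxirane 15 (C3, C2, O1) and chloropyridazine ester 14 (C8a, C8, C7, C6 plus N=N). Bonds form in the order C4–C3, O1–C8a, then C8a–C4a and C6–C5 by intramolecular [4+2] cycloaddition and loss of N2.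
3. Enabling feature: C4 is propargylic to the C4a≡C5 triple bond (the two carbons ring B still lacks), so it can be metalated. C8a is the C–Cl carbon of a 1,2-diazine, alpha to nitrogen and para to the ester, so it accepts the tertiary alkoxide. The N=N bridge between C8a and C6 leaves as N2, and the gem-dimethyl C2 folds the O1–C2–C3–C4 tether.
4. 11 ⇐ salicylaldehyde 6 (dibromo-olefination, then tandem O-vinylation/Sonogashira coupling closes the furan ring); 6 ⇐ aromatic Claisen rearrangement of prenyl ether 5, which sets the 1,1-dimethylallyl group on C7 of the benzofuran.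
5. Ring order: ring A (bought) → furan ring (step 5) → ring B and the pyran ring together (step 7).

Key step: step 7

Assumption: 1, 2, 4, 7, 9 (THF solution), 12, 13, 15, 21 and 22 (THF solution) are taken as commercial; ring B and the pyran ring carry chroman numbering (O1, C2, C3, C4, C4a, C5–C8, C8a) and the target has no stereocentre.

**Route**

Step 1
Reactants: 1 2,4,6-trihydroxybenzaldehyde; 2 chlorotriisopropylsilane
Product: 3 2-hydroxy-4,6-bis(triisopropylsilyloxy)benzaldehyde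
Conditions: TIPSCl (2.1 equiv), imidazole, DMF, 0 °C to rt
Reagents that add atoms: chlorotriisopropylsilane CC(C)[Si](Cl)(C(C)C)C(C)C
Why: Silyl ether formation should stop at the 4,6-bis-ether because the last ortho hydroxyl stays locked in a hydrogen bond to the formyl oxygen, as in the analogous bis-alkoxymethylation of this aldehyde.

Step 2
Reactants: 3 2-hydroxy-4,6-bis(triisopropylsilyloxy)benzaldehyde; 4 3-methylbut-2-en-1-ol
Product: 5 2-(3-methylbut-2-enyloxy)-4,6-bis(triisopropylsilyloxy)benzaldehyde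
Conditions: PPh3, DIAD, THF, 0 °C to rt
Reagents that add atoms: 3-methylbut-2-en-1-ol CC(C)=CCO
Why: Mitsunobu etherification of the acidic ortho-formyl phenol is neutral, so the aryl silyl ethers should survive.

Step 3
Reactants: 5 2-(3-methylbut-2-enyloxy)-4,6-bis(triisopropylsilyloxy)benzaldehyde
Product: 6 2-hydroxy-3-(2-methylbut-3-en-2-yl)-4,6-bis(triisopropylsilyloxy)benzaldehyde
Conditions: Eu(fod)3 [europium tris(6,6,7,7,8,8,8-heptafluoro-2,2-dimethyloctane-3,5-dionate)] (10 mol%), CHCl3, 60 °C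
Reagents that add atoms: none
Why: Aromatic Claisen rearrangement of the aryl prenyl ether, accelerated by chelation of the lanthanide between the formyl and ether oxygens, should deliver the allyl unit with inversion to the only free ortho carbon and so give the 1,1-dimethylallyl group.

Step 4
Reactants: 6 2-hydroxy-3-(2-methylbut-3-en-2-yl)-4,6-bis(triisopropylsilyloxy)benzaldehyde; 7 carbon tetrabromide
Product: 8 2-(2,2-dibromoethenyl)-6-(2-methylbut-3-en-2-yl)-3,5-bis(triisopropylsilyloxy)phenol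
Conditions: CBr4, PPh3, Et3N, CH2Cl2, 0 °C
Reagents that add atoms: carbon tetrabromide BrC(Br)(Br)Br
Why: Ramirez dibromo-olefination (first stage of the Corey–Fuchs sequence) of the aldehyde, with Et3N buffering acid so that the silyl ethers and the free phenol should be retained.

Step 5
Reactants: 8 2-(2,2-dibromoethenyl)-6-(2-methylbut-3-en-2-yl)-3,5-bis(triisopropylsilyloxy)phenol; 9 propyne
Product: 11 7-(2-methylbut-3-en-2-yl)-2-(prop-1-yn-1-yl)-4,6-bis(triisopropylsilyloxy)-1-benzofuran, via 2-bromobenzofuran 10 (not isolated)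
Conditions: propyne (THF solution, excess), Pd/C, CuI, P(4-MeOC6H4)3, i-Pr2NH, toluene–H2O, 100 °C, sealed tube
Reagents that add atoms: propyne CC#C
Why: Tandem copper-catalysed intramolecular Ullmann-type O-vinylation (closing the furan ring to the 2-bromobenzofuran) and Sonogashira coupling of the remaining C–Br bond with propyne, a known one-flask route from gem-dibromovinylphenols to 2-alkynylbenzofurans.

Step 6
Reactants: 12 methyl 4,6-dichloropyridazine-3-carboxylate; 13 2-(trimethylsilyl)ethanol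
Product: 14 methyl 6-chloro-4-[2-(trimethylsilyl)ethoxy]pyridazine-3-carboxylate
Conditions: 13, LiN(SiMe3)2, THF, −78 °C; then 12, −78 to −40 °C
Reagents that add atoms: 2-(trimethylsilyl)ethanol C[Si](C)(C)CCO
Why: Nucleophilic aromatic substitution should occur at C4, the chloride ortho to the ester and para to a ring nitrogen, well before the C6 chloride, and the low temperature should keep the alkoxide off the ester.

Step 7
Reactants: 11 7-(2-methylbut-3-en-2-yl)-2-(prop-1-yn-1-yl)-4,6-bis(triisopropylsilyloxy)-1-benzofuran; 15 2,2-dimethyloxirane; 14 methyl 6-chloro-4-[2-(trimethylsilyl)ethoxy]pyridazine-3-carboxylate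
Product: 19 methyl 5-[7-(2-methylbut-3-en-2-yl)-4,6-bis(triisopropylsilyloxy)-1-benzofuran-2-yl]-2,2-dimethyl-7-[2-(trimethylsilyl)ethoxy]-3,4-dihydro-2H-chromene-6-carboxylate, via lithium alkoxide 16 (not isolated), via pyridazinyl ether 17 (not isolated), via diazabicyclooctatriene 18 (not isolated)
Conditions: n-BuLi, THF, −78 to −30 °C; 15, −78 °C to rt; 14, −40 °C to rt; then THF exchanged for 1,2-dichlorobenzene, 180 °C
Reagents that add atoms: 2,2-dimethyloxirane CC1(C)CO1; methyl 6-chloro-4-[2-(trimethylsilyl)ethoxy]pyridazine-3-carboxylate COC(=O)c1nnc(Cl)cc1OCC[Si](C)(C)C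
Why: n-BuLi should remove a propargylic proton of 11 (C4, acidified by the C4a≡C5 alkyne), and the propargyl/allenyl lithium should open the oxirane by SN2 attack of its unhindered CH2 terminus at the oxirane CH2 (C4–C3) to give tertiary alkoxide 16. 16 should then displace the only chloride of 14, which is alpha to nitrogen and para to the ester (SNAr, O1–C8a), and on heating ether 17 should undergo an intramolecular inverse-electron-demand Diels–Alder reaction of the ester-activated 1,2-diazine (diene C8a–C8–C7–C6) with the electron-rich aryl alkyne, followed by retro-Diels–Alder loss of N2 from 18. The closest known reaction type is the thermal cycloaddition of 3-(alkynyloxy)pyridazines to benzo-fused oxygen heterocycles with extrusion of nitrogen, preceded here by two standard anionic steps in the same flask. The pyran ring closes as the fused ring of the [4+2] step (new C8a–C4a bond across the four-atom O1–C2–C3–C4 tether), ring B closes in the same cycloaddition (C8a–C4a and C6–C5) and aromatises by the cycloreversion, and no stereocentre is formed. Site selectivity is needed three times and the substrates secure it: the aryl-bearing terminus of the ambident anion is hindered, 14 has a single leaving group, and the tether allows only one orientation of alkyne and diazine. The gem-dimethyl group at C2 favours the folded conformer needed for the cycloaddition.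

Step 8
Reactants: 19 methyl 5-[7-(2-methylbut-3-en-2-yl)-4,6-bis(triisopropylsilyloxy)-1-benzofuran-2-yl]-2,2-dimethyl-7-[2-(trimethylsilyl)ethoxy]-3,4-dihydro-2H-chromene-6-carboxylate
Product: 20 {5-[7-(2-methylbut-3-en-2-yl)-4,6-bis(triisopropylsilyloxy)-1-benzofuran-2-yl]-2,2-dimethyl-7-[2-(trimethylsilyl)ethoxy]-3,4-dihydro-2H-chromen-6-yl}methanol
Conditions: i-Bu2AlH, CH2Cl2, −78 to 0 °C; Rochelle salt work-up
Reagents that add atoms: none
Why: Hydride reduction of the aryl ester to the primary alcohol, under which silyl ethers, the terminal alkene and the benzofuran should be inert at low temperature.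

Step 9
Reactants: 20 {5-[7-(2-methylbut-3-en-2-yl)-4,6-bis(triisopropylsilyloxy)-1-benzofuran-2-yl]-2,2-dimethyl-7-[2-(trimethylsilyl)ethoxy]-3,4-dihydro-2H-chromen-6-yl}methanol; 21 diethyl chlorophosphate; 22 (2-methylprop-1-en-1-yl)magnesium bromide
Product: 24 2-{2,2-dimethyl-6-(3-methylbut-2-enyl)-7-[2-(trimethylsilyl)ethoxy]-3,4-dihydro-2H-chromen-5-yl}-7-(2-methylbut-3-en-2-yl)-4,6-bis(triisopropylsilyloxy)-1-benzofuran, via benzylic phosphate 23 (not isolated)
Conditions: n-BuLi, THF, −78 °C; ClP(O)(OEt)2, −78 to −20 °C; then 22, CuI (10 mol%), −40 to 0 °C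
Reagents that add atoms: (2-methylprop-1-en-1-yl)magnesium bromide CC(C)=C[Mg]Br
Why: Copper-catalysed sp3–sp2 cross-coupling of a benzylic phosphate with an alkenyl Grignard reagent forms the bond at the benzylic carbon, so the trisubstituted alkene is placed unambiguously as a prenyl group, and the poorly ionising phosphate should keep the electron-rich benzylic centre from alkylating C3 of the benzofuran.

Step 10
Reactants: 24 2-{2,2-dimethyl-6-(3-methylbut-2-enyl)-7-[2-(trimethylsilyl)ethoxy]-3,4-dihydro-2H-chromen-5-yl}-7-(2-methylbut-3-en-2-yl)-4,6-bis(triisopropylsilyloxy)-1-benzofuran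
Product: 25 Artopetelin C
Conditions: Bu4NF (excess), THF–DMPU, rt to 80 °C, argon; aq. NH4Cl
Reagents that add atoms: none
Why: Fluoride-induced cleavage of both aryl triisopropylsilyl ethers and fluoride-triggered beta-elimination of the aryl 2-(trimethylsilyl)ethyl ether (loss of ethene and Me3SiF) are non-acidic, so the ortho-prenyl and ortho-1,1-dimethylallyl phenols should not cyclise.

**Compound list**

1 | 2,4,6-trihydroxybenzaldehyde | O=Cc1c(O)cc(O)cc1O | starting material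
2 | chlorotriisopropylsilane | CC(C)[Si](Cl)(C(C)C)C(C)C | starting material
3 | 2-hydroxy-4,6-bis(triisopropylsilyloxy)benzaldehyde | O=Cc1c(O)cc(O[Si](C(C)C)(C(C)C)C(C)C)cc1O[Si](C(C)C)(C(C)C)C(C)C | intermediate
4 | 3-methylbut-2-en-1-ol | CC(C)=CCO | starting material
5 | 2-(3-methylbut-2-enyloxy)-4,6-bis(triisopropylsilyloxy)benzaldehyde | O=Cc1c(OCC=C(C)C)cc(O[Si](C(C)C)(C(C)C)C(C)C)cc1O[Si](C(C)C)(C(C)C)C(C)C | intermediate
6 | 2-hydroxy-3-(2-methylbut-3-en-2-yl)-4,6-bis(triisopropylsilyloxy)benzaldehyde | O=Cc1c(O)c(C(C)(C)C=C)c(O[Si](C(C)C)(C(C)C)C(C)C)cc1O[Si](C(C)C)(C(C)C)C(C)C | intermediate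
7 | carbon tetrabromide | BrC(Br)(Br)Br | starting material
8 | 2-(2,2-dibromoethenyl)-6-(2-methylbut-3-en-2-yl)-3,5-bis(triisopropylsilyloxy)phenol | BrC(Br)=Cc1c(O)c(C(C)(C)C=C)c(O[Si](C(C)C)(C(C)C)C(C)C)cc1O[Si](C(C)C)(C(C)C)C(C)C | intermediate
9 | propyne | CC#C | starting material
10 | 2-bromo-7-(2-methylbut-3-en-2-yl)-4,6-bis(triisopropylsilyloxy)-1-benzofuran | Brc1cc2c(O[Si](C(C)C)(C(C)C)C(C)C)cc(O[Si](C(C)C)(C(C)C)C(C)C)c(C(C)(C)C=C)c2o1 | intermediate
11 | 7-(2-methylbut-3-en-2-yl)-2-(prop-1-yn-1-yl)-4,6-bis(triisopropylsilyloxy)-1-benzofuran | CC#Cc1cc2c(O[Si](C(C)C)(C(C)C)C(C)C)cc(O[Si](C(C)C)(C(C)C)C(C)C)c(C(C)(C)C=C)c2o1 | intermediate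
12 | methyl 4,6-dichloropyridazine-3-carboxylate | COC(=O)c1nnc(Cl)cc1Cl | starting material
13 | 2-(trimethylsilyl)ethanol | C[Si](C)(C)CCO | starting material
14 | methyl 6-chloro-4-[2-(trimethylsilyl)ethoxy]pyridazine-3-carboxylate | COC(=O)c1nnc(Cl)cc1OCC[Si](C)(C)C | intermediate
15 | 2,2-dimethyloxirane | CC1(C)CO1 | starting material
16 | lithium 2-methyl-6-[7-(2-methylbut-3-en-2-yl)-4,6-bis(triisopropylsilyloxy)-1-benzofuran-2-yl]hex-5-yn-2-olate | [Li+].[O-]C(C)(C)CCC#Cc1cc2c(O[Si](C(C)C)(C(C)C)C(C)C)cc(O[Si](C(C)C)(C(C)C)C(C)C)c(C(C)(C)C=C)c2o1 | intermediate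
17 | methyl 6-({2-methyl-6-[7-(2-methylbut-3-en-2-yl)-4,6-bis(triisopropylsilyloxy)-1-benzofuran-2-yl]hex-5-yn-2-yl}oxy)-4-[2-(trimethylsilyl)ethoxy]pyridazine-3-carboxylate | COC(=O)c1nnc(OC(C)(C)CCC#Cc2cc3c(O[Si](C(C)C)(C(C)C)C(C)C)cc(O[Si](C(C)C)(C(C)C)C(C)C)c(C(C)(C)C=C)c3o2)cc1OCC[Si](C)(C)C | intermediate
18 | pyran-fused 2,3-diazabicyclo[2.2.2]octa-2,5,7-triene cycloadduct (ester on one bridgehead, ring oxygen on the other) | COC(=O)C12N=NC3(OC(C)(C)CCC3=C1c1cc4c(O[Si](C(C)C)(C(C)C)C(C)C)cc(O[Si](C(C)C)(C(C)C)C(C)C)c(C(C)(C)C=C)c4o1)C=C2OCC[Si](C)(C)C | intermediate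
19 | methyl 5-[7-(2-methylbut-3-en-2-yl)-4,6-bis(triisopropylsilyloxy)-1-benzofuran-2-yl]-2,2-dimethyl-7-[2-(trimethylsilyl)ethoxy]-3,4-dihydro-2H-chromene-6-carboxylate | COC(=O)c1c(OCC[Si](C)(C)C)cc2OC(C)(C)CCc2c1-c1cc3c(O[Si](C(C)C)(C(C)C)C(C)C)cc(O[Si](C(C)C)(C(C)C)C(C)C)c(C(C)(C)C=C)c3o1 | intermediate
20 | {5-[7-(2-methylbut-3-en-2-yl)-4,6-bis(triisopropylsilyloxy)-1-benzofuran-2-yl]-2,2-dimethyl-7-[2-(trimethylsilyl)ethoxy]-3,4-dihydro-2H-chromen-6-yl}methanol | OCc1c(OCC[Si](C)(C)C)cc2OC(C)(C)CCc2c1-c1cc3c(O[Si](C(C)C)(C(C)C)C(C)C)cc(O[Si](C(C)C)(C(C)C)C(C)C)c(C(C)(C)C=C)c3o1 | intermediate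
21 | diethyl chlorophosphate | CCOP(=O)(Cl)OCC | starting material
22 | (2-methylprop-1-en-1-yl)magnesium bromide | CC(C)=C[Mg]Br | starting material
23 | diethyl {5-[7-(2-methylbut-3-en-2-yl)-4,6-bis(triisopropylsilyloxy)-1-benzofuran-2-yl]-2,2-dimethyl-7-[2-(trimethylsilyl)ethoxy]-3,4-dihydro-2H-chromen-6-yl}methyl phosphate | CCOP(=O)(OCC)OCc1c(OCC[Si](C)(C)C)cc2OC(C)(C)CCc2c1-c1cc3c(O[Si](C(C)C)(C(C)C)C(C)C)cc(O[Si](C(C)C)(C(C)C)C(C)C)c(C(C)(C)C=C)c3o1 | intermediate
24 | 2-{2,2-dimethyl-6-(3-methylbut-2-enyl)-7-[2-(trimethylsilyl)ethoxy]-3,4-dihydro-2H-chromen-5-yl}-7-(2-methylbut-3-en-2-yl)-4,6-bis(triisopropylsilyloxy)-1-benzofuran | CC(C)=CCc1c(OCC[Si](C)(C)C)cc2OC(C)(C)CCc2c1-c1cc3c(O[Si](C(C)C)(C(C)C)C(C)C)cc(O[Si](C(C)C)(C(C)C)C(C)C)c(C(C)(C)C=C)c3o1 | intermediate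
25 | Artopetelin C | C=CC(C)(C)c1c(O)cc(O)c2cc(-c3c(CC=C(C)C)c(O)cc4c3CCC(C)(C)O4)oc12 | target

**Step count and risks**

Total step count: 10. Longest linear sequence: 9 steps (steps 1–5, then 7–10); step 6 is a one-step side branch.

Steps most likely to fail:

Step 7. The ambident propargyl/allenyl lithium may react through its aryl-bearing terminus, or n-BuLi may metalate elsewhere, so that mixtures enter the high-temperature stage; the crowded cycloaddition can then be outpaced by decomposition. The fallback sets out from 8 and 15 and comes back at 19. It builds the alkynol by an unambiguous sp–sp2 coupling and runs each event separately. 8 is cyclised alone (CuI, K3PO4, THF, 80 °C) and 2-bromobenzofuran 10 is isolated. 15 is opened with propargylmagnesium bromide (from 3-bromoprop-1-yne and Mg, CuI catalysis) to give 2-methylhex-5-yn-2-ol F1. Sonogashira coupling of 10 with F1 (PdCl2(PPh3)2, CuI, Et3N) gives 2-methyl-6-[7-(2-methylbut-3-en-2-yl)-4,6-bis(triisopropylsilyloxy)-1-benzofuran-2-yl]hex-5-yn-2-ol F2. LiN(SiMe3)2 converts F2 into 16, which is treated with 14 to give isolated 17, and 17 is heated on its own in 1,2-dichlorobenzene to reach 19.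

Step 9. The benzylic phosphate carries ortho and para oxygen donors and may ionise, leading to intramolecular Friedel–Crafts alkylation at C3 of the neighbouring benzofuran, or substitution at the doubly flanked benzylic carbon may stall. The fallback sets out from 20 and comes back at 24 and never places a leaving group on the benzylic carbon. 20 is oxidised (MnO2, CH2Cl2) to 5-[7-(2-methylbut-3-en-2-yl)-4,6-bis(triisopropylsilyloxy)-1-benzofuran-2-yl]-2,2-dimethyl-7-[2-(trimethylsilyl)ethoxy]-3,4-dihydro-2H-chromene-6-carbaldehyde F3. Wittig reaction with (methoxymethylene)triphenylphosphorane gives the methyl enol ether F4 (E/Z mixture). Mild hydrolysis (aq. HCO2H, THF, 0 °C) gives the arylacetaldehyde F5. A second Wittig reaction, with isopropylidenetriphenylphosphorane, gives 24.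

Step 10. Fragmentation of the aryl 2-(trimethylsilyl)ethyl ether may be much slower than Si–O cleavage, so that forcing basic fluoride conditions act on an air-sensitive prenylated triphenolate. The fallback sets out from 19 and comes back at 25. It removes this group early, while its oxygen is ortho to the ester. MgBr2·OEt2 (CH2Cl2–MeNO2) cleaves the ether by chelation to give methyl 7-hydroxy-5-[7-(2-methylbut-3-en-2-yl)-4,6-bis(triisopropylsilyloxy)-1-benzofuran-2-yl]-2,2-dimethyl-3,4-dihydro-2H-chromene-6-carboxylate F6. TIPSOTf and 2,6-lutidine give the tris(silyl ether) ester F7. i-Bu2AlH gives the benzylic alcohol F8. The sequence of step 9 proceeds through the benzylic phosphate F9 (not isolated) to the prenylated tris(silyl ether) F10. Bu4NF at room temperature then only has to cleave three aryl silyl ethers to give 25.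

**Further compounds**

F1 | step 7 | 2-methylhex-5-yn-2-ol | CC(C)(O)CCC#C
F2 | step 7 | 2-methyl-6-[7-(2-methylbut-3-en-2-yl)-4,6-bis(triisopropylsilyloxy)-1-benzofuran-2-yl]hex-5-yn-2-ol | CC(C)(O)CCC#Cc1cc2c(O[Si](C(C)C)(C(C)C)C(C)C)cc(O[Si](C(C)C)(C(C)C)C(C)C)c(C(C)(C)C=C)c2o1
F3 | step 9 | 5-[7-(2-methylbut-3-en-2-yl)-4,6-bis(triisopropylsilyloxy)-1-benzofuran-2-yl]-2,2-dimethyl-7-[2-(trimethylsilyl)ethoxy]-3,4-dihydro-2H-chromene-6-carbaldehyde | O=Cc1c(OCC[Si](C)(C)C)cc2OC(C)(C)CCc2c1-c1cc3c(O[Si](C(C)C)(C(C)C)C(C)C)cc(O[Si](C(C)C)(C(C)C)C(C)C)c(C(C)(C)C=C)c3o1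
F4 | step 9 | 2-{6-(2-methoxyethenyl)-2,2-dimethyl-7-[2-(trimethylsilyl)ethoxy]-3,4-dihydro-2H-chromen-5-yl}-7-(2-methylbut-3-en-2-yl)-4,6-bis(triisopropylsilyloxy)-1-benzofuran (E/Z mixture) | COC=Cc1c(OCC[Si](C)(C)C)cc2OC(C)(C)CCc2c1-c1cc3c(O[Si](C(C)C)(C(C)C)C(C)C)cc(O[Si](C(C)C)(C(C)C)C(C)C)c(C(C)(C)C=C)c3o1
F5 | step 9 | 2-{5-[7-(2-methylbut-3-en-2-yl)-4,6-bis(triisopropylsilyloxy)-1-benzofuran-2-yl]-2,2-dimethyl-7-[2-(trimethylsilyl)ethoxy]-3,4-dihydro-2H-chromen-6-yl}acetaldehyde | O=CCc1c(OCC[Si](C)(C)C)cc2OC(C)(C)CCc2c1-c1cc3c(O[Si](C(C)C)(C(C)C)C(C)C)cc(O[Si](C(C)C)(C(C)C)C(C)C)c(C(C)(C)C=C)c3o1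
F6 | step 10 | methyl 7-hydroxy-5-[7-(2-methylbut-3-en-2-yl)-4,6-bis(triisopropylsilyloxy)-1-benzofuran-2-yl]-2,2-dimethyl-3,4-dihydro-2H-chromene-6-carboxylate | COC(=O)c1c(O)cc2OC(C)(C)CCc2c1-c1cc3c(O[Si](C(C)C)(C(C)C)C(C)C)cc(O[Si](C(C)C)(C(C)C)C(C)C)c(C(C)(C)C=C)c3o1
F7 | step 10 | methyl 5-[7-(2-methylbut-3-en-2-yl)-4,6-bis(triisopropylsilyloxy)-1-benzofuran-2-yl]-2,2-dimethyl-7-(triisopropylsilyloxy)-3,4-dihydro-2H-chromene-6-carboxylate | COC(=O)c1c(O[Si](C(C)C)(C(C)C)C(C)C)cc2OC(C)(C)CCc2c1-c1cc3c(O[Si](C(C)C)(C(C)C)C(C)C)cc(O[Si](C(C)C)(C(C)C)C(C)C)c(C(C)(C)C=C)c3o1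
F8 | step 10 | {5-[7-(2-methylbut-3-en-2-yl)-4,6-bis(triisopropylsilyloxy)-1-benzofuran-2-yl]-2,2-dimethyl-7-(triisopropylsilyloxy)-3,4-dihydro-2H-chromen-6-yl}methanol | OCc1c(O[Si](C(C)C)(C(C)C)C(C)C)cc2OC(C)(C)CCc2c1-c1cc3c(O[Si](C(C)C)(C(C)C)C(C)C)cc(O[Si](C(C)C)(C(C)C)C(C)C)c(C(C)(C)C=C)c3o1
F9 | step 10 | diethyl {5-[7-(2-methylbut-3-en-2-yl)-4,6-bis(triisopropylsilyloxy)-1-benzofuran-2-yl]-2,2-dimethyl-7-(triisopropylsilyloxy)-3,4-dihydro-2H-chromen-6-yl}methyl phosphate | CCOP(=O)(OCC)OCc1c(O[Si](C(C)C)(C(C)C)C(C)C)cc2OC(C)(C)CCc2c1-c1cc3c(O[Si](C(C)C)(C(C)C)C(C)C)cc(O[Si](C(C)C)(C(C)C)C(C)C)c(C(C)(C)C=C)c3o1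
F10 | step 10 | 2-[2,2-dimethyl-6-(3-methylbut-2-enyl)-7-(triisopropylsilyloxy)-3,4-dihydro-2H-chromen-5-yl]-7-(2-methylbut-3-en-2-yl)-4,6-bis(triisopropylsilyloxy)-1-benzofuran | CC(C)=CCc1c(O[Si](C(C)C)(C(C)C)C(C)C)cc2OC(C)(C)CCc2c1-c1cc3c(O[Si](C(C)C)(C(C)C)C(C)C)cc(O[Si](C(C)C)(C(C)C)C(C)C)c(C(C)(C)C=C)c3o1
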